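**Strategy.** The target is cut at the biaryl bond (Suzuki coupling) into a 2,3-cis-oxolane boronate and a bromo-aryltetralin, both made from one tetraol (13) assembled on (S)-malic acid. The tetralin carbocycle (C1, C2, C3, C4, C4a, C8a) is not closed directly: because its C7 phenol is para to C4a and C1 is a p-hydroxybenzylic carbon, a phenoxide para-alkylation first gives a spiro[4.5]decadienone whose five-membered ring holds C1–C4 and C4a. Acid then moves C1 from C4a to C8a (dienone–phenol rearrangement), enlarging the five-membered ring to the six-membered one and setting C1 trans to C2 in one operation.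

Key step: step 15

Remark: TBS = tert-butyldimethylsilyl; 12, 13 and 18 are carried as mixtures of epimers at the benzylic carbinol carbon (written without a descriptor), because that centre is erased in steps 10 and 14.

Step 1
Reactants: 1 (S)-malic acid; 2 pivalaldehyde
Product: 3 [(2S,4S)-2-tert-butyl-5-oxo-1,3-dioxolan-4-yl]acetic acid
Conditions: p-TsOH·H2O (cat.), H2SO4 (cat.), pentane, reflux, Dean–Stark; recrystallisation
Reagents that add atoms: none
Why: Acid-catalysed acetalisation of the α-hydroxy acid unit (first stage of a self-regeneration-of-stereocentres sequence) should give the dioxolanone, the new acetal centre being set cis to the CH2CO2H group under thermodynamic control and enriched by crystallisation.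

Step 2
Reactants: 4 vanillin
Product: 5 3-methoxy-4-(TBS-oxy)benzaldehyde
Conditions: TBSCl, imidazole, DMF, rt
Reagents that add atoms: tert-butyldimethylsilyl chloride CC(C)(C)[Si](C)(C)Cl
Why: Imidazole-promoted silylation of the phenol gives an aryl silyl ether that tolerates the amide bases and hydrides used later.

Step 3
Reactants: 5 3-methoxy-4-(TBS-oxy)benzaldehyde
Product: 6 [3-methoxy-4-(TBS-oxy)phenyl]methanol
Conditions: NaBH4, MeOH, 0 °C
Reagents that add atoms: none
Why: Borohydride reduction of the aldehyde leaves the aryl silyl ether untouched.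

Step 4
Reactants: 6 [3-methoxy-4-(TBS-oxy)phenyl]methanol
Product: 7 4-(bromomethyl)-2-methoxy-1-(TBS-oxy)benzene
Conditions: CBr4, PPh3, CH2Cl2, 0 °C; used fresh
Reagents that add atoms: carbon tetrabromide BrC(Br)(Br)Br
Why: The Appel reaction converts the benzylic alcohol into the bromide under neutral conditions that spare the aryl silyl ether.

Step 5
Reactants: 3 [(2S,4S)-2-tert-butyl-5-oxo-1,3-dioxolan-4-yl]acetic acid; 7 4-(bromomethyl)-2-methoxy-1-(TBS-oxy)benzene
Product: 8 [(2S,4S)-2-tert-butyl-4-{[3-methoxy-4-(TBS-oxy)phenyl]methyl}-5-oxo-1,3-dioxolan-4-yl]acetic acid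
Conditions: LiHMDS (2.1 equiv), THF, −78 °C; then 7, −78 → −30 °C
Reagents that add atoms: none
Why: Self-regeneration-of-stereocentres alkylation: the carboxylate/dioxolanone-enolate dianion is benzylated trans to the tert-butyl group, so the benzyl group takes the place of the original hydrogen and the quaternary carbinol carbon (future tetralin C3 and oxolane C4) is set with retention.

Step 6
Reactants: 8 [(2S,4S)-2-tert-butyl-4-{[3-methoxy-4-(TBS-oxy)phenyl]methyl}-5-oxo-1,3-dioxolan-4-yl]acetic acid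
Product: 9 dimethyl (2S)-2-hydroxy-2-{[3-methoxy-4-(TBS-oxy)phenyl]methyl}butanedioate
Conditions: HCl (1.25 M in MeOH), 0 °C → rt
Reagents that add atoms: methanol CO
Why: Acid-catalysed methanolysis opens the dioxolanone to the methyl α-hydroxy ester and esterifies the free acid (Fischer esterification) without touching the quaternary carbinol, aryl silyl ethers being the more acid-stable silyl ethers.

Step 7
Reactants: 10 5-bromovanillin
Product: 11 3-bromo-5-methoxy-4-(TBS-oxy)benzaldehyde
Conditions: TBSCl, imidazole, DMF, rt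
Reagents that add atoms: tert-butyldimethylsilyl chloride CC(C)(C)[Si](C)(C)Cl
Why: Silylation of the hindered but acidic phenol, as in step 2.

Step 8
Reactants: 9 dimethyl (2S)-2-hydroxy-2-{[3-methoxy-4-(TBS-oxy)phenyl]methyl}butanedioate; 11 3-bromo-5-methoxy-4-(TBS-oxy)benzaldehyde
Product: 12 dimethyl (2S,3R)-3-{[3-bromo-5-methoxy-4-(TBS-oxy)phenyl](hydroxy)methyl}-2-hydroxy-2-{[3-methoxy-4-(TBS-oxy)phenyl]methyl}butanedioate (epimers at the carbinol carbon)
Conditions: LDA (2.2 equiv), THF, −78 → −30 → −78 °C; then 11, −78 °C; AcOH quench at −78 °C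
Reagents that add atoms: none
Why: Fráter–Seebach aldol addition: the lithium-chelated alkoxide–enolate dianion should be attacked by the aldehyde anti to the alkoxide, setting C3 as R, while the carbinol carbon forms unselectively and is erased later; the cold quench avoids retro-aldol and lactonisation–elimination.

Step 9
Reactants: 12 aldol adduct (epimers)
Product: 13 (2S,3R)-3-{[3-bromo-5-methoxy-4-(TBS-oxy)phenyl](hydroxy)methyl}-2-{[3-methoxy-4-(TBS-oxy)phenyl]methyl}butane-1,2,4-triol (epimers at the carbinol carbon)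
Conditions: LiBH4, THF, 0 °C → rt
Reagents that add atoms: none
Why: LiBH4 reduces both methyl esters (and any lactonised material) to primary alcohols without touching the aryl bromide or the aryl silyl ethers.

Step 10
Reactants: 13 tetraol (epimers)
Product: 14 (2S,3S)-1-[3-bromo-5-methoxy-4-(TBS-oxy)phenyl]-3-hydroxy-2,3-bis(hydroxymethyl)-4-[3-methoxy-4-(TBS-oxy)phenyl]butan-1-one
Conditions: activated MnO2 (excess), CH2Cl2, rt; used crude
Reagents that add atoms: none
Why: Activated MnO2 oxidises only the benzylic secondary alcohol, so both carbinol epimers converge on one aryl ketone, which equilibrates with its five-membered hemiketal.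

Step 11
Reactants: 14 hydroxy ketone
Product: 16 (3S,4R,5R)-5-[3-bromo-5-methoxy-4-(TBS-oxy)phenyl]-4-(hydroxymethyl)-3-{[3-methoxy-4-(TBS-oxy)phenyl]methyl}oxolan-3-ol, via cyclic hemiketal 15 (not isolated)
Conditions: Et3SiH (5 equiv), BF3·OEt2 (3 equiv), CH2Cl2, −78 → −40 °C
Reagents that add atoms: none
Why: Ionic hydrogenation of the hemiketal through the 2-aryl oxocarbenium ion: hydride should enter C5 anti to the adjacent C4 hydroxymethyl group and on the face of the C3 oxygen (inside attack on the envelope), which places the aryl group cis to CH2OH and sets C5 as R.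

Step 12
Reactants: 16 cis-oxolane bromide
Product: 17 (3S,4R,5R)-4-(hydroxymethyl)-5-[3-methoxy-5-(4,4,5,5-tetramethyl-1,3,2-dioxaborolan-2-yl)-4-(TBS-oxy)phenyl]-3-{[3-methoxy-4-(TBS-oxy)phenyl]methyl}oxolan-3-ol
Conditions: B2pin2, Pd(dppf)Cl2 (5 mol %), KOAc, 1,4-dioxane, 85 °C
Reagents that add atoms: bis(pinacolato)diboron CC1(C)OB(OC1(C)C)B1OC(C)(C)C(C)(C)O1
Why: Miyaura borylation of the aryl bromide, with free alcohols and aryl silyl ethers tolerated under the KOAc conditions.

Step 13
Reactants: 13 tetraol (epimers)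
Product: 18 (2S,3R)-3-{acetoxy[3-bromo-5-methoxy-4-(TBS-oxy)phenyl]methyl}-2-hydroxy-2-{[3-methoxy-4-(TBS-oxy)phenyl]methyl}butane-1,4-diyl diacetate (epimers at the benzylic carbon)
Conditions: Ac2O, pyridine, 0 °C → rt
Reagents that add atoms: acetic anhydride CC(=O)OC(C)=O
Why: Acetylation of the two primary and the secondary benzylic hydroxyl groups (the tertiary one is left) blocks the C1 oxygen as a nucleophile and turns the benzylic oxygen into a leaving group.

Step 14
Reactants: 18 triacetate (epimers)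
Product: 20 [(1S,2S,3S)-1-(3-bromo-4-hydroxy-5-methoxyphenyl)-3-hydroxy-7-methoxy-8-oxospiro[4.5]deca-6,9-diene-2,3-diyl]dimethanediyl diacetate (both C5 epimers), via quinone methide 19 (not isolated)
Conditions: TBAF (2.2 equiv), THF (0.005 M), −40 → 0 °C; aq NH4Cl
Reagents that add atoms: none
Why: Fluoride frees both phenoxides; the bromo-methoxy phenoxide expels the benzylic acetate (1,6-elimination) to a p-quinone methide, whose exocyclic carbon is attacked by the para carbon of the second phenoxide (5-exo-trig alkylative dearomatisation of the Ar1⁻-5 type, O-attack being geometrically impossible), the C1/C2-trans arrangement being expected from the less eclipsed transition state and the spiro centre forming as a mixture that is erased in step 15.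

Step 15
Reactants: 20 spirodienone diacetate
Product: 21 [(1S,2S,3S)-1-(3-bromo-4-hydroxy-5-methoxyphenyl)-3,7-dihydroxy-6-methoxy-1,2,3,4-tetrahydronaphthalene-2,3-diyl]dimethanediyl diacetate
Conditions: TFA (5 equiv), CH2Cl2, 0 °C → rt
Reagents that add atoms: none
Why: O-protonation of the cross-conjugated dienone gives a hydroxycyclohexadienyl cation in which spiro carbon C5 is flanked by the cationic termini C6 and C10, and C1, a p-hydroxybenzylic carbon, shifts from C5 to C10 (in the limiting stepwise form the C1–C5 bond ionises to a tethered p-hydroxybenzyl cation/phenol pair that recloses at C10), after which loss of H-10 restores the arene. This is the dienone–phenol rearrangement, whose closest precedent is the acid conversion of spiro[4.5]deca-1,4-dien-3-ones into 5,6,7,8-tetrahydro-2-naphthols. No ring is closed from an open chain: the five-membered carbocycle C1–C2–C3–C4–C5 becomes the six-membered ring by the 1,2-shift (in the stepwise limit a 6-exo-trig Friedel–Crafts closure onto the benzylic cation). The new stereocentre, tetralin C1, is set trans to the C2 acetoxymethyl group by the existing C2 and C3 centres: a concerted shift retains the trans arrangement of 20, and the ionised pathway recloses through a chair-like transition state with the aryl group and both CH2OAc groups equatorial, so both C5 epimers and any C1 epimer of 20 should converge. The step needs migration of C1 and not of the C4 methylene, and to C10 and not to C6; the first is secured by the cation-stabilising p-hydroxyaryl group on C1, the second by C10 being unhindered and para to the methoxy group while C6 is flanked by it.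

Step 16
Reactants: 17 oxolane boronate; 21 tetralin bromide
Product: 22 biaryl with the oxolane half as its bis-TBS ether and the tetralin half as its diacetate (the two acetates on the tetralin CH2O groups, the two silyl ethers on the oxolane-side phenols)
Conditions: Pd(OAc)2 (5 mol %), SPhos (10 mol %), K3PO4, toluene/H2O 10:1, 70 °C
Reagents that add atoms: none
Why: Suzuki–Miyaura coupling with a biarylphosphine ligand suited to 2,2′-dioxygenated biaryls; the new axis carries only two ortho substituents and is not a stereo element, and any partial loss of acetyl or silyl groups converges in step 17.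

Step 17
Reactants: 22 protected biaryl
Product: 23 target CNP0344108.1
Conditions: K2CO3, MeOH (degassed), rt; aq NH4Cl
Reagents that add atoms: none
Why: Carbonate-mediated methanolysis removes the two acetates and the two aryl silyl ethers without acid, so the acid-labile 2,3-cis benzylic ether of the oxolane is not ionised.

**Compound list**

1 | (S)-malic acid | O[C@@H](CC(=O)O)C(=O)O | starting material
2 | pivalaldehyde | CC(C)(C)C=O | starting material
3 | [(2S,4S)-2-tert-butyl-5-oxo-1,3-dioxolan-4-yl]acetic acid | OC(=O)C[C@@H]1O[C@H](C(C)(C)C)OC1=O | intermediate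
4 | vanillin | COc1cc(C=O)ccc1O | starting material
5 | 3-methoxy-4-(TBS-oxy)benzaldehyde | COc1cc(C=O)ccc1O[Si](C)(C)C(C)(C)C | intermediate
6 | [3-methoxy-4-(TBS-oxy)phenyl]methanol | COc1cc(CO)ccc1O[Si](C)(C)C(C)(C)C | intermediate
7 | 4-(bromomethyl)-2-methoxy-1-(TBS-oxy)benzene | COc1cc(CBr)ccc1O[Si](C)(C)C(C)(C)C | intermediate
8 | [(2S,4S)-2-tert-butyl-4-{[3-methoxy-4-(TBS-oxy)phenyl]methyl}-5-oxo-1,3-dioxolan-4-yl]acetic acid | OC(=O)C[C@]1(Cc2ccc(O[Si](C)(C)C(C)(C)C)c(OC)c2)O[C@H](C(C)(C)C)OC1=O | intermediate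
9 | dimethyl (2S)-2-hydroxy-2-{[3-methoxy-4-(TBS-oxy)phenyl]methyl}butanedioate | COC(=O)C[C@](O)(C(=O)OC)Cc1ccc(O[Si](C)(C)C(C)(C)C)c(OC)c1 | intermediate
10 | 5-bromovanillin | COc1cc(C=O)cc(Br)c1O | starting material
11 | 3-bromo-5-methoxy-4-(TBS-oxy)benzaldehyde | COc1cc(C=O)cc(Br)c1O[Si](C)(C)C(C)(C)C | intermediate
12 | dimethyl (2S,3R)-3-{[3-bromo-5-methoxy-4-(TBS-oxy)phenyl](hydroxy)methyl}-2-hydroxy-2-{[3-methoxy-4-(TBS-oxy)phenyl]methyl}butanedioate, carbinol epimers | COC(=O)[C@H](C(O)c1cc(OC)c(O[Si](C)(C)C(C)(C)C)c(Br)c1)[C@](O)(C(=O)OC)Cc1ccc(O[Si](C)(C)C(C)(C)C)c(OC)c1 | intermediate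
13 | (2S,3R)-3-{[3-bromo-5-methoxy-4-(TBS-oxy)phenyl](hydroxy)methyl}-2-{[3-methoxy-4-(TBS-oxy)phenyl]methyl}butane-1,2,4-triol, carbinol epimers | OC[C@H](C(O)c1cc(OC)c(O[Si](C)(C)C(C)(C)C)c(Br)c1)[C@](O)(CO)Cc1ccc(O[Si](C)(C)C(C)(C)C)c(OC)c1 | intermediate
14 | (2S,3S)-1-[3-bromo-5-methoxy-4-(TBS-oxy)phenyl]-3-hydroxy-2,3-bis(hydroxymethyl)-4-[3-methoxy-4-(TBS-oxy)phenyl]butan-1-one | OC[C@H](C(=O)c1cc(OC)c(O[Si](C)(C)C(C)(C)C)c(Br)c1)[C@](O)(CO)Cc1ccc(O[Si](C)(C)C(C)(C)C)c(OC)c1 | intermediate
15 | (3S,4S)-2-[3-bromo-5-methoxy-4-(TBS-oxy)phenyl]-3-(hydroxymethyl)-4-{[3-methoxy-4-(TBS-oxy)phenyl]methyl}oxolane-2,4-diol (cyclic hemiketal, C2 epimers) | COc1cc(C[C@@]2(O)COC(O)(c3cc(OC)c(O[Si](C)(C)C(C)(C)C)c(Br)c3)[C@H]2CO)ccc1O[Si](C)(C)C(C)(C)C | intermediate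
16 | (3S,4R,5R)-5-[3-bromo-5-methoxy-4-(TBS-oxy)phenyl]-4-(hydroxymethyl)-3-{[3-methoxy-4-(TBS-oxy)phenyl]methyl}oxolan-3-ol | COc1cc(C[C@@]2(O)CO[C@@H](c3cc(OC)c(O[Si](C)(C)C(C)(C)C)c(Br)c3)[C@H]2CO)ccc1O[Si](C)(C)C(C)(C)C | intermediate
17 | (3S,4R,5R)-4-(hydroxymethyl)-5-[3-methoxy-5-(pinacolboryl)-4-(TBS-oxy)phenyl]-3-{[3-methoxy-4-(TBS-oxy)phenyl]methyl}oxolan-3-ol | COc1cc(C[C@@]2(O)CO[C@@H](c3cc(OC)c(O[Si](C)(C)C(C)(C)C)c(B4OC(C)(C)C(C)(C)O4)c3)[C@H]2CO)ccc1O[Si](C)(C)C(C)(C)C | intermediate
18 | (2S,3R)-3-{acetoxy[3-bromo-5-methoxy-4-(TBS-oxy)phenyl]methyl}-2-hydroxy-2-{[3-methoxy-4-(TBS-oxy)phenyl]methyl}butane-1,4-diyl diacetate, benzylic epimers | CC(=O)OC[C@H](C(OC(C)=O)c1cc(OC)c(O[Si](C)(C)C(C)(C)C)c(Br)c1)[C@](O)(COC(C)=O)Cc1ccc(O[Si](C)(C)C(C)(C)C)c(OC)c1 | intermediate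
19 | (2S,3S)-3-[(3-bromo-5-methoxy-4-oxocyclohexa-2,5-dien-1-ylidene)methyl]-2-hydroxy-2-[(4-hydroxy-3-methoxyphenyl)methyl]butane-1,4-diyl diacetate (p-quinone methide) | CC(=O)OC[C@H](C=C1C=C(OC)C(=O)C(Br)=C1)[C@](O)(COC(C)=O)Cc1ccc(O)c(OC)c1 | intermediate
20 | [(1S,2S,3S)-1-(3-bromo-4-hydroxy-5-methoxyphenyl)-3-hydroxy-7-methoxy-8-oxospiro[4.5]deca-6,9-diene-2,3-diyl]dimethanediyl diacetate, C5 epimers | COC1=CC2(C=CC1=O)C[C@@](O)(COC(C)=O)[C@H](COC(C)=O)[C@H]2c1cc(OC)c(O)c(Br)c1 | intermediate
21 | [(1S,2S,3S)-1-(3-bromo-4-hydroxy-5-methoxyphenyl)-3,7-dihydroxy-6-methoxy-1,2,3,4-tetrahydronaphthalene-2,3-diyl]dimethanediyl diacetate | COc1cc(cc(Br)c1O)[C@H]2c3cc(O)c(OC)cc3C[C@@](O)(COC(C)=O)[C@@H]2COC(C)=O | intermediate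
22 | biaryl: oxolane half as bis-TBS ether, tetralin half as diacetate | COc1cc(C[C@@]2(O)CO[C@@H](c3cc(OC)c(O[Si](C)(C)C(C)(C)C)c(-c4cc([C@H]5c6cc(O)c(OC)cc6C[C@@](O)(COC(C)=O)[C@@H]5COC(C)=O)cc(OC)c4O)c3)[C@H]2CO)ccc1O[Si](C)(C)C(C)(C)C | intermediate
23 | CNP0344108.1: (1S,2S,3S)-1-[4-hydroxy-3-{2-hydroxy-5-[(2R,3R,4S)-4-hydroxy-4-[(4-hydroxy-3-methoxyphenyl)methyl]-3-(hydroxymethyl)oxolan-2-yl]-3-methoxyphenyl}-5-methoxyphenyl]-2,3-bis(hydroxymethyl)-6-methoxy-1,2,3,4-tetrahydronaphthalene-3,7-diol | COc1cc(C[C@@]2(O)CO[C@@H](c3cc(OC)c(O)c(-c4cc([C@H]5c6cc(O)c(OC)cc6C[C@@](O)(CO)[C@@H]5CO)cc(OC)c4O)c3)[C@H]2CO)ccc1O | target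

**Totals.** 17 steps in all. Longest linear sequence: 12 steps (2, 3, 4, 5, 6, 8, 9, 10, 11, 12, 16, 17; the tetralin branch 2–6, 8, 9, 13–17 is equally long).

**Steps most likely to fail**

Step 14 (spirocyclisation). After desilylation the quinone methide may be consumed intermolecularly, or, if an acetyl group is lost or migrates, trapped by the freed primary oxygen to an oxolane, instead of being attacked by the para carbon. The fallback runs the same cyclisation at the carboxyl oxidation level, where no such oxygen nucleophile exists and the leaving group is tethered. It sets out from 12 and comes back at 23. Compound 12 is lactonised (PPTS, toluene, 60 °C) to the paraconate lactone F1, both benzylic epimers being usable. TBAF at high dilution should then expel the lactone carboxylate and give the spirodienone carboxylic acid F2; re-addition of the carboxylate only regenerates a lactone. TFA rearranges F2 to the tetralin hydroxy acid F3, and LiAlH4 reduces acid and ester to the bromo pentol F4. Coupling of F4 with boronate 17 under the conditions of step 16 gives the bis-silyl ether F5, which the conditions of step 17 convert into 23.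

Step 15 (ring expansion). Ionisation of the C1–C5 bond may be followed by diversion of the p-hydroxybenzyl cation (intermolecular capture, participation of the acetoxy groups, elimination at the tertiary alcohol) instead of closure at C10. The fallback removes the p-hydroxy group's push so that only the concerted 1,2-shift remains. It sets out from 20 and comes back at 21. The ring-A phenol of 20 is acetylated (Ac2O, pyridine, 0 °C) to the aryl acetate spirodienone F6, which is rearranged with BF3·OEt2 in CH2Cl2 at −20 °C to the tetralin triacetate F7. Selective aminolysis of the aryl acetate (pyrrolidine, CH2Cl2, 0 °C) returns 21.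

Step 11 (oxocarbenium reduction). Hydride delivery may show poor facial selectivity, the benzylic C–O bond may be reduced further to the ring-opened methylene compound, or the cation may be captured by the neighbouring benzyl arene. The fallback fixes the benzylic centre at the aldol stage and carries it through with retention. It sets out from 12 and comes back at 16. Lactonisation of 12 (PPTS, toluene, 60 °C) and chromatographic separation give the 2,3-cis paraconate lactone F8; its supply depends on the uncontrolled carbinol ratio of step 8, and the other epimer is not lost because LiBH4 turns it into 13 for the tetralin branch. DIBAL-H (CH2Cl2, −78 °C) reduces the ester to the primary alcohol and the lactone to the lactol F9. Et3SiH/BF3·OEt2 at −78 °C then removes the lactol hydroxyl through an oxocarbenium ion at the non-stereogenic carbon, leaving the benzylic centre untouched, and gives 16.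

**Further compounds**

F1 | step 14 | methyl (3R,4S)-2-[3-bromo-5-methoxy-4-(TBS-oxy)phenyl]-4-hydroxy-4-{[3-methoxy-4-(TBS-oxy)phenyl]methyl}-5-oxooxolane-3-carboxylate, C2 epimers | COc1cc(C[C@@]2(O)C(=O)OC(c3cc(OC)c(O[Si](C)(C)C(C)(C)C)c(Br)c3)[C@H]2C(=O)OC)ccc1O[Si](C)(C)C(C)(C)C
F2 | step 14 | (1S,2R,3S)-1-(3-bromo-4-hydroxy-5-methoxyphenyl)-3-hydroxy-7-methoxy-2-(methoxycarbonyl)-8-oxospiro[4.5]deca-6,9-diene-3-carboxylic acid, C5 epimers | COC1=CC2(C=CC1=O)C[C@@](O)(C(=O)O)[C@H](C(=O)OC)[C@H]2c1cc(OC)c(O)c(Br)c1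
F3 | step 14 | (1S,2R,3S)-1-(3-bromo-4-hydroxy-5-methoxyphenyl)-3,7-dihydroxy-6-methoxy-2-(methoxycarbonyl)-1,2,3,4-tetrahydronaphthalene-3-carboxylic acid | COc1cc(cc(Br)c1O)[C@H]2c3cc(O)c(OC)cc3C[C@@](O)(C(=O)O)[C@@H]2C(=O)OC
F4 | step 14 | (1S,2S,3S)-1-(3-bromo-4-hydroxy-5-methoxyphenyl)-2,3-bis(hydroxymethyl)-6-methoxy-1,2,3,4-tetrahydronaphthalene-3,7-diol | COc1cc(cc(Br)c1O)[C@H]2c3cc(O)c(OC)cc3C[C@@](O)(CO)[C@@H]2CO
F5 | step 14 | target with both phenols of the oxolane half as TBS ethers | COc1cc(C[C@@]2(O)CO[C@@H](c3cc(OC)c(O[Si](C)(C)C(C)(C)C)c(-c4cc([C@H]5c6cc(O)c(OC)cc6C[C@@](O)(CO)[C@@H]5CO)cc(OC)c4O)c3)[C@H]2CO)ccc1O[Si](C)(C)C(C)(C)C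
F6 | step 15 | [(1S,2S,3S)-1-(4-acetoxy-3-bromo-5-methoxyphenyl)-3-hydroxy-7-methoxy-8-oxospiro[4.5]deca-6,9-diene-2,3-diyl]dimethanediyl diacetate, C5 epimers | COC1=CC2(C=CC1=O)C[C@@](O)(COC(C)=O)[C@H](COC(C)=O)[C@H]2c1cc(OC)c(OC(C)=O)c(Br)c1
F7 | step 15 | [(1S,2S,3S)-1-(4-acetoxy-3-bromo-5-methoxyphenyl)-3,7-dihydroxy-6-methoxy-1,2,3,4-tetrahydronaphthalene-2,3-diyl]dimethanediyl diacetate | COc1cc(cc(Br)c1OC(C)=O)[C@H]2c3cc(O)c(OC)cc3C[C@@](O)(COC(C)=O)[C@@H]2COC(C)=O
F8 | step 11 | methyl (2R,3R,4S)-2-[3-bromo-5-methoxy-4-(TBS-oxy)phenyl]-4-hydroxy-4-{[3-methoxy-4-(TBS-oxy)phenyl]methyl}-5-oxooxolane-3-carboxylate (2,3-cis) | COc1cc(C[C@@]2(O)C(=O)O[C@@H](c3cc(OC)c(O[Si](C)(C)C(C)(C)C)c(Br)c3)[C@H]2C(=O)OC)ccc1O[Si](C)(C)C(C)(C)C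
F9 | step 11 | (3S,4R,5R)-5-[3-bromo-5-methoxy-4-(TBS-oxy)phenyl]-4-(hydroxymethyl)-3-{[3-methoxy-4-(TBS-oxy)phenyl]methyl}oxolane-2,3-diol (lactol, C2 epimers) | COc1cc(C[C@@]2(O)C(O)O[C@@H](c3cc(OC)c(O[Si](C)(C)C(C)(C)C)c(Br)c3)[C@H]2CO)ccc1O[Si](C)(C)C(C)(C)C
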